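**Remark on the chemistry.** Locants are eremophilane locants: ring A = C1–C5 and C10, ring B = C5–C10, C3 carries the ester oxygen, C4 and C5 the methyl groups, C11 is the propanoate CH. The starting materials 1, 3, 6, 7 and 21 and (+)-Ipc2BOMe are taken to be commercial.

## Retrosynthetic overview

1. The angelate at C3 and a silyl ether on the same oxygen are removed last; what remains is the bicyclic enone 19.
2. Enabling feature: in ring B the C6=C7–C8=O enone flanks the fusion bond, so C5 is alpha to C6 (as an aldehyde carbon) and C10 is beta to the C8 ketone; C6 and C8 are 1,5-related across C5–C10.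
3. Hence one operation on the acyclic keto aldehyde enone 16: ring A closes first through C5–C10 (intramolecular enamine Michael addition, sets C5 and C10), ring B second through C6=C7 (aldol condensation).
4. 16 comes from cross-metathesis at C9=C10 of vinyl ketone 5 (C11 from the Roche ester) with aldehyde 15 (C3/C4 by anti crotylboration, C5/C6 by Wacker oxidation and methoxymethylenation).

Key step: step 9

## Route

Step 1
Reactants: 1 methyl (2R)-3-hydroxy-2-methylpropanoate
Product: 2 methyl (2S)-3-iodo-2-methylpropanoate
Conditions: PPh3, I2, imidazole, CH2Cl2, 0 °C to rt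
Reagents that add atoms: iodine, II
Why: Appel-type iodination replaces the primary hydroxyl by iodide without touching the stereocentre, whose descriptor changes from R to S only through the CIP priorities.

Step 2
Reactants: 2 methyl (2S)-3-iodo-2-methylpropanoate; 3 acryloyl chloride
Product: 5 methyl (2R)-2-methyl-4-oxohex-5-enoate, via alkylzinc iodide 4 (not isolated)
Conditions: Zn dust (activated with BrCH2CH2Br and Me3SiCl, cat.), THF, 35 °C; then 3, Pd(PPh3)4 (5 mol %), THF, 0 °C to rt
Reagents that add atoms: none
Why: Zinc insertion gives an ester-bearing alkylzinc iodide that keeps its configuration, and Negishi acylation with the unsaturated acid chloride under zerovalent palladium catalysis should give the vinyl ketone without conjugate addition.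

Step 3
Reactants: 6 (4Z)-hept-4-enal; 7 (2E)-but-2-ene
Product: 11 (3R,4S,7Z)-3-methyldeca-1,7-dien-4-ol, via (E)-crotylpotassium 8 (not isolated), via (E)-crotyldiisopinocampheylborane 9 (not isolated), via borinate ester 10 (not isolated)
Conditions: 7, KOt-Bu, n-BuLi, THF, −78 to −45 °C; (+)-Ipc2BOMe, −78 °C; BF3·OEt2; 6, −78 °C; then 3 M NaOH, 30 % H2O2, rt
Reagents that add atoms: none
Why: Brown crotylboration through a chair-like Zimmerman–Traxler transition state, in which the E crotyl geometry gives the anti pair and the isopinocampheyl groups derived from (−)-α-pinene select the aldehyde face that gives the 4S carbinol.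

Step 4
Reactants: 11 (3R,4S,7Z)-3-methyldeca-1,7-dien-4-ol
Product: 12 tert-butyldimethyl{[(3R,4S,7Z)-3-methyldeca-1,7-dien-4-yl]oxy}silane
Conditions: TBSOTf, 2,6-lutidine, CH2Cl2, −78 to 0 °C
Reagents that add atoms: tert-butyldimethylsilyl trifluoromethanesulfonate, CC(C)(C)[Si](C)(C)OS(=O)(=O)C(F)(F)F
Why: Standard silylation of a secondary alcohol; the ether masks the C3 oxygen to the end and keeps it from forming a lactol with the later aldehyde.

Step 5
Reactants: 12 tert-butyldimethyl{[(3R,4S,7Z)-3-methyldeca-1,7-dien-4-yl]oxy}silane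
Product: 13 (3S,4S,7Z)-4-[(tert-butyldimethylsilyl)oxy]-3-methyldec-7-en-2-one
Conditions: PdCl2 (10 mol %), CuCl (30 mol %), O2 (1 atm), DMF/H2O 7:1, rt
Reagents that add atoms: water, O
Why: Tsuji–Wacker oxidation gives the methyl ketone with Markovnikov selectivity, and the monosubstituted terminal alkene should react much faster than the Z-1,2-disubstituted one.

Step 6
Reactants: 13 (3S,4S,7Z)-4-[(tert-butyldimethylsilyl)oxy]-3-methyldec-7-en-2-one
Product: 14 tert-butyl{[(3Z,7S,8R)-10-methoxy-8,9-dimethyldeca-3,9-dien-7-yl]oxy}dimethylsilane (enol ether E/Z mixture)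
Conditions: MeOCH2PPh3Cl, KHMDS, THF, 0 °C; then 13, −78 °C to rt
Reagents that add atoms: (methoxymethyl)triphenylphosphonium chloride, COC[P+](c1ccccc1)(c1ccccc1)c1ccccc1.[Cl-]
Why: Wittig methoxymethylenation adds the future C6 as an enol ether at low temperature, which should leave the alpha stereocentre and the beta silyloxy group intact; the enol ether geometry is of no consequence.

Step 7
Reactants: 14 tert-butyl{[(3Z,7S,8R)-10-methoxy-8,9-dimethyldeca-3,9-dien-7-yl]oxy}dimethylsilane
Product: 15 (3R,4S,7Z)-4-[(tert-butyldimethylsilyl)oxy]-2,3-dimethyldec-7-enal (C2 epimers)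
Conditions: PPTS (0.3 equiv), acetone/H2O 9:1, 50 °C
Reagents that add atoms: water, O
Why: Mild acid hydrolysis of the enol ether gives the alpha-branched aldehyde while the secondary silyl ether survives; the new centre (C5) forms as a mixture, which does not matter because it becomes an enamine carbon in step 9.

Step 8
Reactants: 15 (3R,4S,7Z)-4-[(tert-butyldimethylsilyl)oxy]-2,3-dimethyldec-7-enal; 5 methyl (2R)-2-methyl-4-oxohex-5-enoate
Product: 16 methyl (2R,5E,9S,10R)-9-[(tert-butyldimethylsilyl)oxy]-2,10,11-trimethyl-4,12-dioxododec-5-enoate (C11 epimers)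
Conditions: 5 (3 equiv), second-generation Hoveyda–Grubbs catalyst RuCl2(H2IMes)(=CH-C6H4-2-O-i-Pr) (5 mol %), CH2Cl2, 40 °C
Reagents that add atoms: none
Why: Cross-metathesis of a 1,2-disubstituted alkene with an excess of the electron-poor vinyl ketone should give the E enone; aldehyde, silyl ether and ester are tolerated and but-1-ene leaves the mixture.

Step 9
Reactants: 16 methyl (2R,5E,9S,10R)-9-[(tert-butyldimethylsilyl)oxy]-2,10,11-trimethyl-4,12-dioxododec-5-enoate
Product: 19 methyl (2R)-2-[(4aR,7S,8R,8aR)-7-[(tert-butyldimethylsilyl)oxy]-8,8a-dimethyl-3-oxo-3,4,4a,5,6,7,8,8a-octahydronaphthalen-2-yl]propanoate, via keto aldehyde 17 (not isolated), via aldol 18 (not isolated)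
Conditions: pyrrolidine (0.5 equiv), AcOH (0.5 equiv), toluene, rt; then 60 °C
Reagents that add atoms: none
Why: Pyrrolidine converts the alpha-branched aldehyde of 16 into the C5=C6 enamine (which erases the unfixed C5 centre), this adds to C10 of the E enone and, after hydrolysis to keto aldehyde 17, the C7 enamine of the C8 ketone attacks the now non-enolisable C6 aldehyde and aldol 18 loses water to give the C6=C7 enone. The closest known reaction type is the amine-mediated Robinson annulation of alpha,alpha-disubstituted aldehydes with vinyl ketones (Stork enamine Michael addition, then aldol condensation), combined with the known amine-catalysed intramolecular Michael addition of aldehydes to enones. Ring A closes 6-exo-trig through the C5–C10 bond and ring B 6-(enolendo)-exo-trig through C6–C7, followed by E1cB dehydration. C10 should be set in a chair-like transition state in which the C3 silyloxy group is equatorial (an axial one would be 1,3-diaxial to a substituent of the fully substituted C5), which places the C4 methyl axial and forces the enone arm at C10 equatorial, since an axial arm would be syn-axial to that methyl. At C5 the planar enamine carbon, the smaller group, should take the axial site anti to the C4 methyl and the C5 methyl the equatorial one, so that the two methyl groups become cis and C6 and C9 cis, which leads to the cis-fused enone after the aldol step. The step needs facial selectivity at the C5 enamine relative to the C3/C4 pair (the competing mode with the C5 methyl axial would give the 5-epimeric trans-fused enone), for which the anti C3/C4 pair gives only the modest bias described, and chemoselectivity in the aldol step, which is secured because C5 is quaternary and only attack of C7 on C6 gives a six-membered ring.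

Step 10
Reactants: 19 methyl (2R)-2-[(4aR,7S,8R,8aR)-7-[(tert-butyldimethylsilyl)oxy]-8,8a-dimethyl-3-oxo-3,4,4a,5,6,7,8,8a-octahydronaphthalen-2-yl]propanoate
Product: 20 methyl (2R)-2-[(4aR,7S,8R,8aR)-7-hydroxy-8,8a-dimethyl-3-oxo-3,4,4a,5,6,7,8,8a-octahydronaphthalen-2-yl]propanoate
Conditions: HF·pyridine, THF/pyridine, 0 °C to rt
Reagents that add atoms: none
Why: Fluoride-mediated desilylation under weakly acidic conditions, which should spare the enone, the methyl ester and the C11 centre next to the ester.

Step 11
Reactants: 20 methyl (2R)-2-[(4aR,7S,8R,8aR)-7-hydroxy-8,8a-dimethyl-3-oxo-3,4,4a,5,6,7,8,8a-octahydronaphthalen-2-yl]propanoate; 21 angelic acid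
Product: 23 methyl (2R)-2-[(4aR,7S,8R,8aR)-8,8a-dimethyl-7-{[(2Z)-2-methylbut-2-enoyl]oxy}-3-oxo-3,4,4a,5,6,7,8,8a-octahydronaphthalen-2-yl]propanoate, via mixed anhydride 22 (not isolated)
Conditions: 21, 2,4,6-trichlorobenzoyl chloride, Et3N, toluene, rt; then 20, 80 °C
Reagents that add atoms: none
Why: Yamaguchi-type esterification through the mixed anhydride, run without a nucleophilic catalyst because that is the established way to acylate hindered secondary alcohols with angelic acid without Z to E isomerisation to the tiglate; no stereocentre is touched.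

## Compound list

1 | methyl (2R)-3-hydroxy-2-methylpropanoate (Roche ester) | COC(=O)[C@H](C)CO | starting material
2 | methyl (2S)-3-iodo-2-methylpropanoate | COC(=O)[C@H](C)CI | intermediate
3 | acryloyl chloride | C=CC(=O)Cl | starting material
4 | [(2S)-3-methoxy-2-methyl-3-oxopropyl]zinc iodide | COC(=O)[C@H](C)C[Zn]I | intermediate
5 | methyl (2R)-2-methyl-4-oxohex-5-enoate | COC(=O)[C@H](C)CC(=O)C=C | intermediate
6 | (4Z)-hept-4-enal | CC/C=C\CCC=O | starting material
7 | (2E)-but-2-ene | C/C=C/C | starting material
8 | (E)-crotylpotassium | C/C=C/C[K] | intermediate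
9 | (E)-crotyldiisopinocampheylborane (isopinocampheyl groups from (−)-α-pinene) | C/C=C/CB([C@H]1C[C@H]2C[C@@H]([C@@H]1C)C2(C)C)[C@H]1C[C@H]2C[C@@H]([C@@H]1C)C2(C)C | intermediate
10 | (3R,4S,7Z)-3-methyldeca-1,7-dien-4-yl diisopinocampheylborinate | CC/C=C\CC[C@H](OB([C@H]1C[C@H]2C[C@@H]([C@@H]1C)C2(C)C)[C@H]1C[C@H]2C[C@@H]([C@@H]1C)C2(C)C)[C@H](C)C=C | intermediate
11 | (3R,4S,7Z)-3-methyldeca-1,7-dien-4-ol | CC/C=C\CC[C@H](O)[C@H](C)C=C | intermediate
12 | tert-butyldimethyl{[(3R,4S,7Z)-3-methyldeca-1,7-dien-4-yl]oxy}silane | CC/C=C\CC[C@H](O[Si](C)(C)C(C)(C)C)[C@H](C)C=C | intermediate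
13 | (3S,4S,7Z)-4-[(tert-butyldimethylsilyl)oxy]-3-methyldec-7-en-2-one | CC/C=C\CC[C@H](O[Si](C)(C)C(C)(C)C)[C@H](C)C(C)=O | intermediate
14 | tert-butyl{[(3Z,7S,8R)-10-methoxy-8,9-dimethyldeca-3,9-dien-7-yl]oxy}dimethylsilane (enol ether E/Z mixture) | CC/C=C\CC[C@H](O[Si](C)(C)C(C)(C)C)[C@H](C)C(C)=COC | intermediate
15 | (3R,4S,7Z)-4-[(tert-butyldimethylsilyl)oxy]-2,3-dimethyldec-7-enal (C2 epimers) | CC/C=C\CC[C@H](O[Si](C)(C)C(C)(C)C)[C@H](C)C(C)C=O | intermediate
16 | methyl (2R,5E,9S,10R)-9-[(tert-butyldimethylsilyl)oxy]-2,10,11-trimethyl-4,12-dioxododec-5-enoate (C11 epimers) | COC(=O)[C@H](C)CC(=O)/C=C/CC[C@H](O[Si](C)(C)C(C)(C)C)[C@H](C)C(C)C=O | intermediate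
17 | methyl (2R)-5-[(1R,2S,3R,4S)-4-[(tert-butyldimethylsilyl)oxy]-2-formyl-2,3-dimethylcyclohexyl]-2-methyl-4-oxopentanoate (keto aldehyde, ring A closed) | CC(C)(C)[Si](C)(C)O[C@H]1CC[C@H](CC(=O)C[C@@H](C)C(=O)OC)[C@](C)(C=O)[C@H]1C | intermediate
18 | aldol: the 1-hydroxy-3-oxodecahydronaphthalen-2-yl analogue of 19 (hydroxyl on C6, hydrogen on C7, both centres unfixed) | CC(C)(C)[Si](C)(C)O[C@H]1CC[C@@H]2CC(=O)C([C@@H](C)C(=O)OC)C(O)[C@]2(C)[C@H]1C | intermediate
19 | methyl (2R)-2-[(4aR,7S,8R,8aR)-7-[(tert-butyldimethylsilyl)oxy]-8,8a-dimethyl-3-oxo-3,4,4a,5,6,7,8,8a-octahydronaphthalen-2-yl]propanoate | CC(C)(C)[Si](C)(C)O[C@H]1CC[C@@H]2CC(=O)C([C@@H](C)C(=O)OC)=C[C@]2(C)[C@H]1C | intermediate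
20 | methyl (2R)-2-[(4aR,7S,8R,8aR)-7-hydroxy-8,8a-dimethyl-3-oxo-3,4,4a,5,6,7,8,8a-octahydronaphthalen-2-yl]propanoate | O[C@H]1CC[C@@H]2CC(=O)C([C@@H](C)C(=O)OC)=C[C@]2(C)[C@H]1C | intermediate
21 | angelic acid, (2Z)-2-methylbut-2-enoic acid | C/C=C(/C)C(=O)O | starting material
22 | (2Z)-2-methylbut-2-enoic 2,4,6-trichlorobenzoic anhydride | C/C=C(/C)C(=O)OC(=O)c1c(Cl)cc(Cl)cc1Cl | intermediate
23 | methyl (2R)-2-[(4aR,7S,8R,8aR)-8,8a-dimethyl-7-{[(2Z)-2-methylbut-2-enoyl]oxy}-3-oxo-3,4,4a,5,6,7,8,8a-octahydronaphthalen-2-yl]propanoate (CNP0323033.1) | C/C=C(/C)C(=O)O[C@H]1CC[C@@H]2CC(=O)C([C@@H](C)C(=O)OC)=C[C@]2(C)[C@H]1C | target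

## Step count and risks

Total step count: 11.
Longest linear sequence: 9 steps (steps 3 to 11, from 6).

**Step 9 (key step).** What may go wrong: the facial selectivity at the C5 enamine carbon may be poor, because the preference for the enamine carbon over the methyl group in the axial site is small. The methyl-axial mode would then deliver the 5-epimeric trans-fused enone; the Michael addition may also be slow against reversible amine addition to the enone. Fallback (reagent control by a stoichiometric chiral amine instead of substrate control): setting out from 16, condensation with (R)-1-phenylethylamine (4 Å molecular sieves, CH2Cl2) should give the aldimine of 16 F1. On warming (THF, 50 °C) its secondary enamine tautomer should add to the enone in a compact aza-ene-type Michael reaction in which the amine stereocentre shields one enamine face, giving the ring A imine F2. Both enantiomers of the amine are available, so the one that reinforces the substrate preference would be kept. Hydrolysis (aqueous AcOH) gives keto aldehyde 17, now isolated, and aldol condensation (pyrrolidine, AcOH, toluene, 60 °C) comes back to the route at 19.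

**Step 6.** What may go wrong: the basic ylide may enolise the methyl ketone, which would epimerise the alpha stereocentre (C4) or eliminate the beta silyloxy group. Fallback (non-basic methylenation, then oxidation-level adjustment): setting out from 13, Petasis methylenation with Cp2TiMe2 (toluene, 65 °C) should give the 1,1-disubstituted alkene F3. Hydroboration with 9-BBN, which prefers the 1,1-disubstituted terminal alkene over the Z-disubstituted one, followed by NaBO3 oxidation gives the primary alcohol F4. Dess–Martin oxidation comes back to the route at 15.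

**Step 11.** What may go wrong: the angelate may isomerise to the tiglate during acyl activation, or acylation of the hindered C3 hydroxyl may be slow enough that prolonged heating with base epimerises C11. Fallback (the Z alkene is built on the ester instead of being carried in the acid): setting out from 20, esterification with 2-[bis(2,2,2-trifluoroethoxy)phosphoryl]propanoic acid (DCC, cat. DMAP, CH2Cl2) gives the phosphonopropanoate ester of 20 F5. Still–Gennari olefination with acetaldehyde (KHMDS, 18-crown-6, THF, −78 °C) should give the Z-2-methylbut-2-enoate and comes back to the route at 23.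

## Further compounds

F1 | step 9 | (R)-1-phenylethyl aldimine of 16 | COC(=O)[C@H](C)CC(=O)/C=C/CC[C@H](O[Si](C)(C)C(C)(C)C)[C@H](C)C(C)/C=N/[C@H](C)c1ccccc1
F2 | step 9 | (R)-1-phenylethyl aldimine of keto aldehyde 17 | CC(C)(C)[Si](C)(C)O[C@H]1CC[C@H](CC(=O)C[C@@H](C)C(=O)OC)[C@](C)(/C=N/[C@H](C)c2ccccc2)[C@H]1C
F3 | step 6 | tert-butyl{[(3Z,7S,8R)-8,9-dimethyldeca-3,9-dien-7-yl]oxy}dimethylsilane | CC/C=C\CC[C@H](O[Si](C)(C)C(C)(C)C)[C@H](C)C(C)=C
F4 | step 6 | (3R,4S,7Z)-4-[(tert-butyldimethylsilyl)oxy]-2,3-dimethyldec-7-en-1-ol (C2 epimers) | CC/C=C\CC[C@H](O[Si](C)(C)C(C)(C)C)[C@H](C)C(C)CO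
F5 | step 11 | 2-[bis(2,2,2-trifluoroethoxy)phosphoryl]propanoate ester of 20 at the C3 oxygen | CC(C(=O)O[C@H]1CC[C@@H]2CC(=O)C([C@@H](C)C(=O)OC)=C[C@]2(C)[C@H]1C)P(=O)(OCC(F)(F)F)OCC(F)(F)F
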